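## Retrosynthetic overview

- **Feature:** ring A of this 2-aryl-3-methylbenzofuran shares only the C3a–C7a bond with the furan. Its single substituent is OH on C6, para to C3a. Ring A is therefore the aromatised [4+2] adduct of a furan C=C bond and a 1-methoxy-3-silyloxybutadiene.
- **Disconnection 1 (last ring):** cut C7–C7a and C3a–C4, back to a 2-aryl-3-methyl-4-nitrofuran. Nitro on future C3a makes future C7a the electrophilic terminus and later leaves as nitrous acid.
- **Disconnection 2 (furan):** cut O1–C7a, back to the γ-keto nitroenamine ArCO–CH(CH3)–C(NO2)=CH–NMe2. This is built on the ring-B propiophenone one atom at a time: CH2 (future C3a) by α-methylenation, N by conjugate addition of nitrite, CH (future C7a) from DMF dimethyl acetal.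
- **Ring order:** ring B is bought as flopropione and dressed first (C-prenyl, two MOM groups, O-methyl). The furan closes in step 7 and ring A in step 8. MOM removal ends the route.

Key step: step 8

Ar stands for 2-methoxy-4,6-bis(methoxymethoxy)-3-(3-methylbut-2-enyl)phenyl.

Remark on the chemistry: the stereocentres of 6, 7, 9, 10 and 13 arise without control. They are carried as racemates or mixtures and all vanish on aromatisation, and the target is achiral. Compound 10 is drawn as the E isomer expected for a tertiary nitroenamine; its geometry has no bearing on step 7.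

## Route

**Step 1**
Reactants: 1 flopropione, 1-(2,4,6-trihydroxyphenyl)propan-1-one; 2 prenyl bromide, 1-bromo-3-methylbut-2-ene
Product: 3 1-[2,4,6-trihydroxy-3-(3-methylbut-2-enyl)phenyl]propan-1-one
Conditions: KOH (1 equiv), H2O, 0 °C → rt
Reagents that add atoms: none
Why: Aqueous-base C-alkylation of the ambident phloroglucinolate is the standard entry to mono-C-prenyl acylphloroglucinols, the two free ring positions of 1 are equivalent so only one mono-C-prenyl isomer can form, and over-alkylated material is removed by chromatography.

**Step 2**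
Reactants: 3 1-[2,4,6-trihydroxy-3-(3-methylbut-2-enyl)phenyl]propan-1-one
Product: 4 1-[2-hydroxy-4,6-bis(methoxymethoxy)-3-(3-methylbut-2-enyl)phenyl]propan-1-one
Conditions: MOMCl (2.1 equiv), i-Pr2NEt, CH2Cl2, 0 °C
Reagents that add atoms: chloromethyl methyl ether, COCCl
Why: MOM ether formation (Williamson type) takes the unchelated 4-OH and the less hindered ortho 6-OH, while the 2-OH, wedged between prenyl and acyl and hydrogen-bonded to the ketone, should stay free.

**Step 3**
Reactants: 4 1-[2-hydroxy-4,6-bis(methoxymethoxy)-3-(3-methylbut-2-enyl)phenyl]propan-1-one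
Product: 5 1-Ar-propan-1-one, 1-[2-methoxy-4,6-bis(methoxymethoxy)-3-(3-methylbut-2-enyl)phenyl]propan-1-one
Conditions: MeI, K2CO3, DMF, rt → 40 °C
Reagents that add atoms: iodomethane, CI
Why: Williamson O-methylation of the one remaining, chelated phenol puts OMe between the acyl carbon and the prenyl carbon as in the target, and K2CO3 is too weak to enolise the ketone, so no C-methylation is expected.

**Step 4**
Reactants: 5 1-Ar-propan-1-one
Product: 8 1-Ar-2-methylprop-2-en-1-one, via Mannich base 6 (not isolated), via trimethylammonium iodide 7 (not isolated)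
Conditions: LDA, THF, −78 °C; CH2=NMe2+ I−, −78 °C → rt; MeI, rt; sat. aq NaHCO3, CH2Cl2
Reagents that add atoms: N,N-dimethylmethyleneiminium iodide (Eschenmoser's salt), C=[N+](C)C.[I-]; iodomethane, CI (its methyl group is carried only by 7 and leaves with the amine)
Why: A Mannich reaction of the preformed lithium enolate, quaternisation and Hofmann-type β-elimination give the α-methylene ketone under base-only conditions that spare the MOM and prenyl groups, and the new CH2 is future C3a.

**Step 5**
Reactants: 8 1-Ar-2-methylprop-2-en-1-one
Product: 9 1-Ar-2-methyl-3-nitropropan-1-one (racemic)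
Conditions: NaNO2 (2 equiv), AcOH (2 equiv), THF–H2O, 0 °C → rt, argon, dark; used without chromatography
Reagents that add atoms: sodium nitrite, [Na+].[O-]N=O
Why: Conjugate (Michael) addition of nitrite to an enone in a NaNO2/AcOH buffer is the known route to β-nitro carbonyl compounds; nitrogen and not carbon must be added here, because the methylene carbon already is future C3a and a nitromethane adduct would be one carbon too long and could close only to a 4H-pyran after aminomethylenation.

**Step 6**
Reactants: 9 1-Ar-2-methyl-3-nitropropan-1-one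
Product: 10 (E)-4-(dimethylamino)-1-Ar-2-methyl-3-nitrobut-3-en-1-one (racemic)
Conditions: Me2NCH(OMe)2 (1.5 equiv), toluene, rt → 40 °C
Reagents that add atoms: N,N-dimethylformamide dimethyl acetal, COC(OC)N(C)C
Why: In this aminomethylenation of a primary nitroalkane with an amide acetal, the CH2NO2 group is by far the most acidic site, its nitronate captures the formamidinium ion, and loss of methanol gives a push–pull nitroenamine whose nitro group sits on an sp2 carbon and can no longer leave by β-elimination; the new CH is future C7a.

**Step 7**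
Reactants: 10 (E)-4-(dimethylamino)-1-Ar-2-methyl-3-nitrobut-3-en-1-one
Product: 11 2-Ar-3-methyl-4-nitrofuran
Conditions: TFA (1.2 equiv), CH2Cl2, 0 °C → rt
Reagents that add atoms: none
Why: In this Paal–Knorr-type closure of a masked 2-nitro-1,4-ketoaldehyde, acid activates the nitroenamine carbon as an electrophile, the ketone oxygen closes the five-membered ring as phenols do in 3-nitrochromone syntheses, and loss of the C3 proton and of dimethylamine (which neutralises the acid and so shields the MOM ethers) gives the aromatic furan with nitro in place.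

**Step 8**
Reactants: 11 2-Ar-3-methyl-4-nitrofuran; 12 trans-1-methoxy-3-(trimethylsilyloxy)buta-1,3-diene (Danishefsky's diene)
Product: 15 2-Ar-3-methyl-1-benzofuran-6-ol (4',6'-bis-O-methoxymethyl glycybenzofuran), via nitro cycloadduct 13 (not isolated), via aryl trimethylsilyl ether 14 (not isolated)
Conditions: 12 (5 equiv, two portions), K2CO3 (anhydrous powder, 2 equiv), BHT (cat.), toluene, sealed tube, 120 °C; then 1 M aq citric acid, THF, rt
Reagents that add atoms: none
Why: This is a polar, normal-electron-demand Diels–Alder reaction of a nitro-activated heteroaromatic C=C bond, the type known for nitrofurans, nitropyrroles and nitroindoles with 1-methoxy-3-silyloxybutadienes: nitro on furan C4 makes C5 the electrophilic terminus, the nucleophilic CH2 of 12 bonds there first (C7–C7a), and C3a–C4 follows in the same asynchronous, at the limit zwitterionic, event. Ring A is thus closed by an intermolecular [4+2] cycloaddition that gives the cis-fused adduct 13. The tertiary nitro group of 13 is allylic to the C2=C3 enol ether and should leave readily together with the C7a hydrogen, which restores the furan; 1,4-loss of methanol (C4–OMe, C7–H) then aromatises the carbocycle to 14, and the citric acid wash frees the C6 phenol. The three stereocentres of 13 (C3a, C4, C7a) follow only from suprafacial addition and are all erased, so no facial or endo/exo control is needed. The selectivity that matters is regiochemical and positional: pairing the diene CH2 with the carbon β to nitro puts the silyloxy carbon at C6 and not C5, while the C2=C3 furan bond (tetrasubstituted, donor-substituted) and the prenyl alkene are unactivated. K2CO3 and the excess diene should take up the nitrous acid before it reaches the prenyl group or the electron-rich rings.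

**Step 9**
Reactants: 15 4',6'-bis-O-methoxymethyl glycybenzofuran
Product: 16 glycybenzofuran, 4-(6-hydroxy-3-methyl-1-benzofuran-2-yl)-5-methoxy-6-(3-methylbut-2-enyl)benzene-1,3-diol
Conditions: HCl (1.25 M in MeOH), 0 °C → rt
Reagents that add atoms: none
Why: Acid-catalysed acetal exchange with methanol removes both aryl MOM ethers, as is routine for prenylated phenols, and dilute acid at or below room temperature should leave the 3'-prenyl/4'-OH pair uncyclised.

## Compound list

| No. | Name | SMILES | Role |
|---|---|---|---|
| 1 | flopropione | CCC(=O)c1c(O)cc(O)cc1O | starting material |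
| 2 | prenyl bromide | CC(C)=CCBr | starting material |
| 3 | 1-[2,4,6-trihydroxy-3-(3-methylbut-2-enyl)phenyl]propan-1-one | CCC(=O)c1c(O)cc(O)c(CC=C(C)C)c1O | intermediate |
| 4 | 1-[2-hydroxy-4,6-bis(methoxymethoxy)-3-(3-methylbut-2-enyl)phenyl]propan-1-one | CCC(=O)c1c(OCOC)cc(OCOC)c(CC=C(C)C)c1O | intermediate |
| 5 | 1-[2-methoxy-4,6-bis(methoxymethoxy)-3-(3-methylbut-2-enyl)phenyl]propan-1-one | CCC(=O)c1c(OCOC)cc(OCOC)c(CC=C(C)C)c1OC | intermediate |
| 6 | 3-(dimethylamino)-1-Ar-2-methylpropan-1-one (racemic Mannich base) | CN(C)CC(C)C(=O)c1c(OCOC)cc(OCOC)c(CC=C(C)C)c1OC | intermediate |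
| 7 | 3-Ar-N,N,N,2-tetramethyl-3-oxopropan-1-aminium iodide (racemic) | C[N+](C)(C)CC(C)C(=O)c1c(OCOC)cc(OCOC)c(CC=C(C)C)c1OC.[I-] | intermediate |
| 8 | 1-Ar-2-methylprop-2-en-1-one | C=C(C)C(=O)c1c(OCOC)cc(OCOC)c(CC=C(C)C)c1OC | intermediate |
| 9 | 1-Ar-2-methyl-3-nitropropan-1-one (racemic) | CC(C[N+](=O)[O-])C(=O)c1c(OCOC)cc(OCOC)c(CC=C(C)C)c1OC | intermediate |
| 10 | (E)-4-(dimethylamino)-1-Ar-2-methyl-3-nitrobut-3-en-1-one (racemic) | CN(C)/C=C(/[N+](=O)[O-])C(C)C(=O)c1c(OCOC)cc(OCOC)c(CC=C(C)C)c1OC | intermediate |
| 11 | 2-[2-methoxy-4,6-bis(methoxymethoxy)-3-(3-methylbut-2-enyl)phenyl]-3-methyl-4-nitrofuran | Cc1c([N+](=O)[O-])coc1-c1c(OCOC)cc(OCOC)c(CC=C(C)C)c1OC | intermediate |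
| 12 | trans-1-methoxy-3-(trimethylsilyloxy)buta-1,3-diene | CO/C=C/C(=C)O[Si](C)(C)C | starting material |
| 13 | cis-fused 2-Ar-4-methoxy-3-methyl-3a-nitro-6-(trimethylsilyloxy)-3a,4,7,7a-tetrahydro-1-benzofuran (racemic, C4 undefined) | CC1=C(c3c(OCOC)cc(OCOC)c(CC=C(C)C)c3OC)O[C@@H]2CC(O[Si](C)(C)C)=CC(OC)[C@]12[N+](=O)[O-] | intermediate |
| 14 | 2-Ar-3-methyl-6-(trimethylsilyloxy)-1-benzofuran | COc1c(CC=C(C)C)c(OCOC)cc(OCOC)c1-c1oc2cc(O[Si](C)(C)C)ccc2c1C | intermediate |
| 15 | 4',6'-bis-O-methoxymethyl glycybenzofuran | COc1c(CC=C(C)C)c(OCOC)cc(OCOC)c1-c1oc2cc(O)ccc2c1C | intermediate |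
| 16 | glycybenzofuran | COc1c(CC=C(C)C)c(O)cc(O)c1-c1oc2cc(O)ccc2c1C | target |

Total step count: 9
Longest linear sequence: 9 steps (1 → 16)

## Steps most likely to fail

**Step 8.** The nitrofuran carries a methyl and an electron-rich aryl donor and may be too weak an electrophile. Thermal decay of the diene could then outrun the cycloaddition, or the nitrous acid released could attack the prenyl alkene. In the fallback, ring A is brought in as a finished arene instead of being built. The fallback sets out from ketone 5. A palladium-catalysed enolate α-arylation (Pd2(dba)3, XPhos, NaOtBu, toluene, 80 °C) uses 1-bromo-2,4-bis(methoxymethoxy)benzene F1, itself made from 4-bromoresorcinol with MOMCl and i-Pr2NEt. It should give 2-[2,4-bis(methoxymethoxy)phenyl]-1-Ar-propan-1-one F2. HCl in methanol then removes all four MOM groups, and the freed ortho-phenol cyclodehydrates onto the ketone. This places the second hydroxyl para to C3a and comes back to the route at target 16.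

**Step 6.** The ketone α-hydrogen of 9 lies β to the nitro group, so base-induced loss of nitrous acid back to enone 8 may be faster than C–C bond formation at the nitronate. The fallback removes the acidifying carbonyl for this one operation and sets out from 9. Luche reduction (NaBH4, CeCl3·7H2O, MeOH, −20 °C) should give 1-Ar-2-methyl-3-nitropropan-1-ol F3, which cannot undergo that elimination. DMF dimethyl acetal converts it into (E)-4-(dimethylamino)-1-Ar-2-methyl-3-nitrobut-3-en-1-ol F4. Dess–Martin periodinane (NaHCO3, CH2Cl2) reoxidises the benzylic alcohol, which comes back to the route at 10.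

**Step 5.** Nitrogen oxides formed from nitrous acid may add across the trisubstituted prenyl alkene, and the reversible nitrite addition may lie on the wrong side for this α-branched enone. The fallback replaces conjugate addition in acid by substitution under neutral conditions and sets out from ketone 5. The lithium enolate (LDA, THF, −78 °C) is hydroxymethylated with monomeric formaldehyde to 3-hydroxy-1-Ar-2-methylpropan-1-one F5. Appel-type iodination (I2, PPh3, imidazole, CH2Cl2) gives 3-iodo-1-Ar-2-methylpropan-1-one F6. AgNO2 in Et2O in the dark (Victor Meyer reaction) then displaces iodide, which comes back to the route at 9.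

## Further compounds

F1 | step 8 | 1-bromo-2,4-bis(methoxymethoxy)benzene | COCOc1ccc(Br)c(OCOC)c1
F2 | step 8 | 2-[2,4-bis(methoxymethoxy)phenyl]-1-[2-methoxy-4,6-bis(methoxymethoxy)-3-(3-methylbut-2-enyl)phenyl]propan-1-one (racemic) | CC(C(=O)c1c(OCOC)cc(OCOC)c(CC=C(C)C)c1OC)c1ccc(OCOC)cc1OCOC
F3 | step 6 | 1-[2-methoxy-4,6-bis(methoxymethoxy)-3-(3-methylbut-2-enyl)phenyl]-2-methyl-3-nitropropan-1-ol (diastereomer mixture) | CC(C[N+](=O)[O-])C(O)c1c(OCOC)cc(OCOC)c(CC=C(C)C)c1OC
F4 | step 6 | (E)-4-(dimethylamino)-1-[2-methoxy-4,6-bis(methoxymethoxy)-3-(3-methylbut-2-enyl)phenyl]-2-methyl-3-nitrobut-3-en-1-ol (diastereomer mixture) | CN(C)/C=C(/[N+](=O)[O-])C(C)C(O)c1c(OCOC)cc(OCOC)c(CC=C(C)C)c1OC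
F5 | step 5 | 3-hydroxy-1-[2-methoxy-4,6-bis(methoxymethoxy)-3-(3-methylbut-2-enyl)phenyl]-2-methylpropan-1-one (racemic) | CC(CO)C(=O)c1c(OCOC)cc(OCOC)c(CC=C(C)C)c1OC
F6 | step 5 | 3-iodo-1-[2-methoxy-4,6-bis(methoxymethoxy)-3-(3-methylbut-2-enyl)phenyl]-2-methylpropan-1-one (racemic) | CC(CI)C(=O)c1c(OCOC)cc(OCOC)c(CC=C(C)C)c1OC
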